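If the complex with four exchanged is wanted intact beside unreacted starting complex, the number to find is how many of its lifetimes the run lasts.

    starting complex + incoming ligand ⇌ leaving ligand + complex with one exchanged (K1 = 0.59, k1 = 0.23 M⁻¹ min⁻¹)
    complex with one exchanged + incoming ligand ⇌ leaving ligand + complex with two exchanged (K2 = 0.34, k2 = 0.17 M⁻¹ min⁻¹)
    complex with two exchanged + incoming ligand ⇌ leaving ligand + complex with three exchanged (K3 = 0.83, k3 = 0.35 M⁻¹ min⁻¹)
    complex with three exchanged + incoming ligand ⇌ leaving ligand + complex with four exchanged (K4 = 18, k4 = 0.42 M⁻¹ min⁻¹)
    complex with four exchanged ⇌ isomer of the product (K5 = 2.8, k5 = 0.0047 min⁻¹)
    starting complex + complex with four exchanged → side product (k6 = 7.2 M⁻¹ min⁻¹)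

| flask | starting complex | incoming ligand | time | remark |
|---|---|---|---|---|
| green | 20 mM (fed, over 64.0 min) | 1.20 equiv | 80 min | a stirred flask in which starting complex is dosed at a steady rate over 64.0 min without added volume, worked up at 80 min |
| ochre | 20 mM | 1.20 equiv |  | a single well-mixed tank run continuously and read at steady state, 80 min in it on average |
| grey | 20 mM | 1.20 equiv | 80 min | a closed flask charged with all of it at once and left for 80 min |
| teal | 20 mM | 1.20 equiv (fed, over 64.0 min) | 80 min | all but incoming ligand at the start; incoming ligand goes in evenly over 64.0 min, the run ends at 80 min |

- percentages count the starting complex that a species holds: one side product counts as two
- the stated concentrations are those of everything mixed, before any reaction; amounts are the same in each set-up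
- the feed brings no volume worth counting
- run time (green): 80 min

- the set-up with the highest share of complex with four exchanged in all that became complex with four exchanged or isomer of the product or side product, at the outlet or at the end ("none" if the first two lie within 2 percentage points) (green / ochre / grey / teal / none)
- share of complex with four exchanged in all that became complex with four exchanged or isomer of the product or side product, at the outlet or at the end, green
- share of complex with four exchanged in all that became complex with four exchanged or isomer of the product or side product, at the outlet or at the end, ochre
- share of complex with four exchanged in all that became complex with four exchanged or isomer of the product or side product, at the outlet or at the end, grey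
- share of complex with four exchanged in all that became complex with four exchanged or isomer of the product or side product, at the outlet or at the end, teal

The top rung of the ladder is step 6. At the charged concentrations in grey, the complex with four exchanged has a half-life of 4.8 min by step 6, shorter than the 150 min of the forward rate of its isomerisation and short against the 80 min run. In grey it therefore decays pseudo-first-order and its level follows its own formation. Below that rung lie the exchange steps, whose forward half-lives at the charged concentrations in grey run from 69 min to 170 min, and the forward half-life of 130 min for step 1 is longer than the run.

Integrating step 1 forward, with the ligand excess of 4.00 mM held constant, makes the ratio of ligand to starting complex grow as an exponential. That ratio reaches 1.29 in grey, which by this forward reckoning leaves 13.7 mM of starting complex. The capture number, k6 times starting complex times run time, is then 7.90 for grey.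

Each complex with four exchanged lost by step 6 counts double as side product. If formation grows as time to the power n, the level is close to the rate over the loss rate plus n/t, so with the isomer set aside the estimated share is (n + 1) / (2Z + n − 1). Counting rungs gives powers of 3 for grey, 4 for green and 7 for teal, where ligand enters every rung. This reckoning scales them by 0.667, a judgement for thinning reagents and back steps.

For green and teal, the same forward reckoning over a mean contact time of 48.0 min gives an estimate of 15.7 mM of starting complex, so Z is 9.06. For ochre, the forward tank balance leaves 14.8 mM, so Z is 8.55. The steady share there is one over (1 + 2Z + 0.331), the last term being the isomer.

| Set-up | This reckoning | Forecast |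
|---|---|---|
| green | 18.5 % | 19 % |
| ochre | 5.42 % | 5.2 % |
| grey | 17.9 % | 17 % |
| teal | 26.0 % | 25 % |

The forecast names teal, saying of that flask “Formation rises most steeply at the end”, and this reckoning puts the same flask highest, though its figures differ from the forecast's in the table.

The simulation gives 18.8 % for green, 5.25 % for ochre, 16.4 % for grey and 25.3 % for teal, which makes teal the highest. Grey read at 30 min is the neighbouring flask. The closed form gives an estimate of 17.1 mM of starting complex there, and the capture number is 3.70 against 7.90 at the full run time. With grey's power unchanged, the rule gives 35.7 %, and the flask reads 35.2 %.

The constants used here are assumed; the flask was simulated.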